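Assumption: the target is drawn as the free bis(hydrogen sulfate). Aryl hydrogen sulfates hydrolyse under their own acidity when concentrated, so the disulfate is carried as its bis(triethylammonium) salt and the free acid is liberated only in the last operation, cold, on a sulfonic acid resin.

## Structural features

The target is a flavonol: ring A, a benzene ring of the phloroglucinol type, is fused to ring C, a 4-pyranone, and ring C carries the catechol ring B at C2 through a single C–C bond. The molecule is flat and has no stereocentre, so no stereochemical relationship has to be set. Five oxygens sit on the periphery: O3 on ring C and O7 on ring A carry hydrogen sulfate esters, while O5 (hydrogen-bonded to the C4 carbonyl), O3′ and O4′ are free. The sulfate monoesters are the fragile groups, since they are ionic, acid-labile and awkward to purify on silica, and so they must come late. The catechol and the enolic 3-hydroxy-4-pyranone are oxidised in alkali under air, and ring A with its three oxygens is very prone to electrophilic substitution. The real difficulty is therefore not the carbon framework but telling five hydroxyls apart and finding a last deprotection that spares the O–S bonds. The key step exploits the C2(aryl)–C3(OH)–C4(=O) array of ring C. This array is a constitutional isomer of a hydrated 2-benzylidene-1-benzofuran-3-one in which O1 sits on the carbon next to the ketone and not on the benzylic carbon. Moving O1 from one carbon to the other enlarges a five-membered ring to ring C and leaves an oxygen at C3.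

## Logic of the disconnections

14 back to 12: the bonds cut are the two O–CH2Ph bonds at O3′ and O4′, together with the ion pairs to triethylammonium. They go last because hydrogenolysis is the one deprotection that leaves aryl and enol sulfates untouched, and because the free catechol is the most oxidation-prone part of the molecule. The gain is a lipophilic salt with a single free phenol that can be handled in organic solvents. The forward step must not reduce the C2–C3 double bond or cleave S–O, and the acid form must be released cold, through 13.

12 back to 11: the O3–S and O7–S bonds are cut. Sulfation is placed as late as possible because everything before it is then neutral and chromatographable. The demand is selectivity among three free hydroxyls. O5 is locked in a six-membered hydrogen bond to the C4 carbonyl and is the least nucleophilic, and the two hydroxyls that would compete, O3′ and O4′, are the benzylated ones.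

11 back to 10: two arenesulfonyl groups are put back on O5 and O7. They are there because ring A has to be electron-poor during the halogenation and inert during the ring enlargement. The gain is one protecting group that tolerates bromine and cold alkali, and both copies fall off in one saponification. The forward step needs S–O cleavage by hydroxide without opening of the pyranone, hence exclusion of oxygen. The two alkaline operations could be run in one flask, but isolating 10 gives a non-phenolic, easily purified compound at the point where most by-products arise.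

10 back to 6 (the strategic cut): O1–C2 and C3–O are cut and O1 is reattached to the carbon that becomes C3, which contracts ring C to a five-membered furanone bearing two bromines. The reason is that the C3 oxygen then arrives from hydroxide during ring formation, so no separate oxidation of C3 is needed. The forward step demands that the ring-A phenoxide, once released, closes on the benzylic carbon faster than that carbon is solvolysed.

6 back to 5: the two C–Br bonds are cut, which leads to an alkene. The demand is that bromine adds to the exocyclic double bond and does not substitute ring A or ring B.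

5 back to 3 and 4: the two sulfonate O–S bonds are cut. A methanesulfonate would be the obvious choice, but its acidic α-hydrogens are a liability next to a ketone in alkali (sulfene fragmentation, or aldol closure of the sulfonyl carbanion onto the carbonyl to a sultone). A 4-methylbenzenesulfonate has no such hydrogen and deactivates ring A just as well.

3 back to 1 and 2: the exocyclic C=C bond is cut by a retro-aldol condensation. This gives two commercial pieces: 1 carries ring A with all its oxygens and the future O1, and 2 carries ring B with the catechol already benzylated. The forward step only has to deliver the alkene, and its geometry becomes irrelevant once the dibromide is consumed.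

## Other disconnections considered

Alternative 1: The cut is made at C3–C4 and at the C2–C3 double bond, so that C3 with its oxygen comes from a one-carbon ylide.
- Forward step: the silyl ester A2 (tert-butyldimethylsilyl 2-{[3,4-bis(benzyloxy)benzoyl]oxy}-4,6-bis(methoxymethoxy)benzoate) would be treated with two equivalents of the phosphorane A3 ({[2-(trimethylsilyl)ethoxy]methylidene}triphenylphosphorane). The first equivalent is acylated at carbon by the silyl ester and the second converts the acylphosphonium salt into a keto ylide. That ylide olefinates the neighbouring aryl ester carbonyl in an intramolecular Wittig reaction and closes ring C as A1 (2-[3,4-bis(benzyloxy)phenyl]-5,7-bis(methoxymethoxy)-3-[2-(trimethylsilyl)ethoxy]chromen-4-one).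
- In its favour: O3 arrives on C3 already masked by a fluoride-labile group orthogonal to the benzyl ethers. No electrophilic halogen is needed, so ring A can stay as electron-rich acetals, and no strong aqueous alkali touches the ring system. On functional-group tolerance it would be the better plan.
- Against it here: an α-alkoxy ylide is a weaker carbon nucleophile and a stronger base than the silylmethylene ylides for which this annulation is established. The Wittig step must form a fully substituted enol ether on the carbonyl of an electron-rich dialkoxybenzoate, a poor electrophile. A2 would also need four or five steps of selective aroylation, acetalisation and silylation on a benzoic acid that decarboxylates easily.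
- Comparison: the two MOM groups of A1 come off together, so O5 and O7 would be told apart at the sulfation by the same chelation argument as in the chosen plan, and the two plans are equal there. In step economy the chosen plan should be ahead, at seven steps against roughly ten or eleven.

Alternative 2: The cut takes C4 out as carbon monoxide and divides the rest into a phenol and an alkyne, so C4–C4a, C3–C4 and O1–C2 are disconnected.
- Forward step: 2-iodo-3,5-bis(methoxymethoxy)phenol A5, 4-ethynyl-1,2-bis(benzyloxy)benzene A6 and carbon monoxide A7 would combine under PdCl2(PPh3)2 in a secondary amine. Zerovalent palladium adds to the C–I bond, CO inserts, the acyl group couples with the alkyne, and the phenol oxygen adds 6-endo to the ynone to give flavone A4 (2-[3,4-bis(benzyloxy)phenyl]-5,7-bis(methoxymethoxy)chromen-4-one).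
- In its favour: three bonds and ring C are made in one catalytic operation from three simple components. In convergence and bond economy of the key step it is better than the chosen plan. A6 would be one homologation step from 2, and no bromine is involved.
- Against it here: A4 has no oxygen at C3, so a later C3 oxidation would be needed, with its own selectivity question. The ynone can also close 5-exo to an aurone, and only the amine steers it. A5 is a hindered, electron-rich aryl iodide flanked by two oxygen substituents, and making it requires selective double protection of a symmetrical triphenol and iodination next to the free hydroxyl and not between the acetals. CO is a toxic gas.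
- Comparison: the chosen ring enlargement installs O3 in the bond-forming event, which is its structural advantage. Differentiation of O5 from O7 is again left to chelation (equal). About ten steps would be expected.

Alternative 3: The cut is at C3–C4 and O1–C8a, so ring A enters as an acylating agent whose ortho fluorine later serves as leaving group for the ring oxygen.
- Forward step: the lithium enolate of A9 (1-[3,4-bis(benzyloxy)phenyl]-2-[(4-methoxybenzyl)oxy]ethan-1-one) would be C-acylated by 2,4,6-trifluorobenzoyl chloride A10. On warming with K2CO3 the enolate oxygen of the resulting 1,3-diketone would displace an ortho fluoride by intramolecular nucleophilic aromatic substitution, giving A8 (2-[3,4-bis(benzyloxy)phenyl]-5,7-difluoro-3-[(4-methoxybenzyl)oxy]chromen-4-one).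
- In its favour: O3 is in place and masked by a group orthogonal to benzyl, the ring closure is of a robust type, and neither bromine nor strong aqueous alkali is needed. Most importantly, the fluorines at C5 and C7 are chemically distinct and could in principle be exchanged one after the other for two different alkoxides. That would distinguish O5 from O7 by construction, a real advantage over the chosen plan, which relies on the low nucleophilicity of the chelated O5.
- Against it here: the two fluoride displacements are extra steps. After the first alkoxide has entered, the ring is electron-rich and the second substitution should be sluggish, and forcing alkoxide conditions endanger C2 of the pyranone. Which fluorine reacts first would have to be established. The enolate of A9 may be acylated at oxygen, and the oxygen placed at C7 needs a third orthogonal protecting group.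
- Comparison: on regiocontrol of the sulfation it is the better plan. On step economy (around eleven steps) and on the certainty of the individual steps the chosen plan is preferred.

Key step: step 4

## Route

Step 1
Reactants: 1 4,6-dihydroxy-1-benzofuran-3(2H)-one; 2 3,4-bis(benzyloxy)benzaldehyde
Product: 3 (Z)-2-[3,4-bis(benzyloxy)benzylidene]-4,6-dihydroxy-1-benzofuran-3(2H)-one
Conditions: KOH (50% aq), MeOH, 60 °C; then 1 M HCl
Reagents that add atoms: none
Why: Base-mediated aldol condensation of the C2 methylene of the benzofuranone with a non-enolisable aldehyde; dehydration is driven by conjugation and the Z isomer (aryl cis to O1) is the thermodynamic one. The free phenols are carried as phenoxides and the benzyl ethers are inert to alkali.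

Step 2
Reactants: 3 (Z)-2-[3,4-bis(benzyloxy)benzylidene]-4,6-dihydroxy-1-benzofuran-3(2H)-one; 4 4-methylbenzenesulfonyl chloride
Product: 5 (Z)-2-[3,4-bis(benzyloxy)benzylidene]-3-oxo-2,3-dihydro-1-benzofuran-4,6-diyl bis(4-methylbenzenesulfonate)
Conditions: TsCl (2.5 equiv), K2CO3, acetone, 50 °C
Reagents that add atoms: 4-methylbenzenesulfonyl chloride (4), Cc1ccc(S(=O)(=O)Cl)cc1
Why: O-Sulfonylation of both phenoxides; the hydroxyl peri to the furanone carbonyl is only weakly chelated and should react. Tosylates are chosen over mesylates because they have no acidic α-hydrogen next to the ketone, and they make ring A electron-poor for step 3.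

Step 3
Reactants: 5 (Z)-2-[3,4-bis(benzyloxy)benzylidene]-3-oxo-2,3-dihydro-1-benzofuran-4,6-diyl bis(4-methylbenzenesulfonate)
Product: 6 2-bromo-2-{bromo[3,4-bis(benzyloxy)phenyl]methyl}-3-oxo-2,3-dihydro-1-benzofuran-4,6-diyl bis(4-methylbenzenesulfonate), racemic anti adduct (2R,αS)/(2S,αR)
Conditions: Br2 (1.05 equiv), CH2Cl2, 0 °C, dark
Reagents that add atoms: bromine, BrBr
Why: Electrophilic anti addition of bromine to the styrene-type double bond; ring A is deactivated by two sulfonates and the acyl group, and ring B, conjugated to the enone, should substitute more slowly than the alkene adds with one equivalent at 0 °C. The two new stereocentres (anti from the Z alkene, racemic) are erased in step 4, so their control is immaterial.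

Step 4
Reactants: 6 2-bromo-2-{bromo[3,4-bis(benzyloxy)phenyl]methyl}-3-oxo-2,3-dihydro-1-benzofuran-4,6-diyl bis(4-methylbenzenesulfonate)
Product: 10 2-[3,4-bis(benzyloxy)phenyl]-3-hydroxy-4-oxo-4H-chromene-5,7-diyl bis(4-methylbenzenesulfonate), via C2 hemiketal 7 (not isolated), via ring-opened bromo diketone 8 (not isolated), via 2-arylchromane-3,4-dione 9 (not isolated)
Conditions: KOH (0.5 M aq, 4 equiv), 1,4-dioxane, 0 → 20 °C, Ar; then AcOH
Reagents that add atoms: potassium hydroxide, [K+].[OH-]
Why: Auwers flavonol synthesis, the alkali-induced ring enlargement of an aurone dibromide. Hydroxide replaces the C2 bromide, an α-bromo ether that reacts through its oxocarbenium ion, and gives hemiketal 7. The oxyanion of 7 collapses to the 1,2-diketone 8 and releases O1 as a phenoxide stabilised by the ortho acyl group and the two sulfonates. This phenoxide displaces the benzyloxy-activated benzylic bromide in a 6-exo-tet closure, which forms the O1–C2 bond of ring C and gives 9; enolisation to the aromatic 3-hydroxy-4-pyranone 10 is irreversible, and the oxygen brought in by hydroxide becomes the C3 hydroxyl. No stereocentre is created and both centres of 6 are erased, so either diastereomer of 6 converges on 10. The step needs the six-membered O-alkylation to outrun solvolysis of the benzylic bromide, E2 loss of HBr to a bromo-aurone and benzilic acid rearrangement of 8; the intramolecular attack on an ionisable benzylic halide, the absence of an alcohol cosolvent and the low temperature should secure this. The tosylates have no α-hydrogen, so neither sulfene fragmentation nor aldol closure onto the ketone can occur, and they should survive cold dilute alkali; if one were lost after ring closure, step 5 would converge anyway.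

Step 5
Reactants: 10 2-[3,4-bis(benzyloxy)phenyl]-3-hydroxy-4-oxo-4H-chromene-5,7-diyl bis(4-methylbenzenesulfonate)
Product: 11 2-[3,4-bis(benzyloxy)phenyl]-3,5,7-trihydroxy-4H-chromen-4-one
Conditions: KOH (2 M aq, 6 equiv), 1,4-dioxane, degassed, 60 °C, Ar; then 1 M HCl
Reagents that add atoms: none
Why: Saponification of aryl sulfonates by attack of hydroxide at sulfur; both departing phenoxides are conjugated with the C4 carbonyl, so cleavage should occur well below the temperatures simple aryl tosylates need. The flavonol is present as its enolate, which resists addition at C2, oxygen is excluded to prevent oxidative ring opening, and the benzyl ethers are inert.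

Step 6
Reactants: 11 2-[3,4-bis(benzyloxy)phenyl]-3,5,7-trihydroxy-4H-chromen-4-one
Product: 12 bis(triethylammonium) 2-[3,4-bis(benzyloxy)phenyl]-5-hydroxy-4-oxo-4H-chromene-3,7-diyl disulfate
Conditions: SO3·NEt3 (5 equiv), Et3N, DMF, 50 °C; Sephadex LH-20
Reagents that add atoms: sulfur trioxide–triethylamine complex, CC[N+](CC)(CC)S(=O)(=O)[O-]
Why: O-Sulfation with a sulfur trioxide–amine complex; the acidic O7 and the enolic O3 react, whereas O5 is held in a strong hydrogen bond to the C4 carbonyl and is the position that resists such reagents. O3′ and O4′ are blocked as benzyl ethers, and the product is obtained directly as the bis(triethylammonium) salt.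

Step 7
Reactants: 12 bis(triethylammonium) 2-[3,4-bis(benzyloxy)phenyl]-5-hydroxy-4-oxo-4H-chromene-3,7-diyl disulfate
Product: 14 quercetin 3,7-di-O-sulfate, 2-(3,4-dihydroxyphenyl)-5-hydroxy-4-oxo-4H-chromene-3,7-diyl bis(hydrogen sulfate), via debenzylated bis(triethylammonium) salt 13 (not isolated)
Conditions: H2 (1 atm), 10% Pd/C, MeOH/H2O, 20 °C; filter; Dowex 50W-X8 (H+ form), H2O, 0–5 °C; freeze-dry
Reagents that add atoms: none
Why: Hydrogenolysis of benzyl aryl ethers over Pd/C; aryl and enol sulfate salts and the chromone double bond are stable to these conditions. The free acid is liberated by cation exchange in the cold and freeze-dried at once to limit acid-catalysed loss of SO3.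

## Compound list

1 | 4,6-dihydroxy-1-benzofuran-3(2H)-one | O=C1COc2cc(O)cc(O)c12 | starting material
2 | 3,4-bis(benzyloxy)benzaldehyde | O=Cc1ccc(OCc2ccccc2)c(OCc2ccccc2)c1 | starting material
3 | (Z)-2-[3,4-bis(benzyloxy)benzylidene]-4,6-dihydroxy-1-benzofuran-3(2H)-one | O=C1/C(=C/c2ccc(OCc3ccccc3)c(OCc3ccccc3)c2)Oc2cc(O)cc(O)c21 | intermediate
4 | 4-methylbenzenesulfonyl chloride | Cc1ccc(S(=O)(=O)Cl)cc1 | starting material
5 | (Z)-2-[3,4-bis(benzyloxy)benzylidene]-3-oxo-2,3-dihydro-1-benzofuran-4,6-diyl bis(4-methylbenzenesulfonate) | O=C1/C(=C/c2ccc(OCc3ccccc3)c(OCc3ccccc3)c2)Oc2cc(OS(=O)(=O)c3ccc(C)cc3)cc(OS(=O)(=O)c3ccc(C)cc3)c21 | intermediate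
6 | 2-bromo-2-{bromo[3,4-bis(benzyloxy)phenyl]methyl}-3-oxo-2,3-dihydro-1-benzofuran-4,6-diyl bis(4-methylbenzenesulfonate), racemic anti adduct, (2R,αS) enantiomer drawn | O=C1c2c(OS(=O)(=O)c3ccc(C)cc3)cc(OS(=O)(=O)c3ccc(C)cc3)cc2O[C@]1(Br)[C@@H](Br)c1ccc(OCc2ccccc2)c(OCc2ccccc2)c1 | intermediate
7 | 2-{bromo[3,4-bis(benzyloxy)phenyl]methyl}-2-hydroxy-3-oxo-2,3-dihydro-1-benzofuran-4,6-diyl bis(4-methylbenzenesulfonate), diastereomer mixture, not isolated | O=C1c2c(OS(=O)(=O)c3ccc(C)cc3)cc(OS(=O)(=O)c3ccc(C)cc3)cc2OC1(O)C(Br)c1ccc(OCc2ccccc2)c(OCc2ccccc2)c1 | intermediate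
8 | 3-[3,4-bis(benzyloxy)phenyl]-3-bromo-1-{2-hydroxy-4,6-bis[(4-methylbenzenesulfonyl)oxy]phenyl}propane-1,2-dione, racemic, phenoxide in the flask, not isolated | O=C(C(=O)C(Br)c1ccc(OCc2ccccc2)c(OCc2ccccc2)c1)c1c(O)cc(OS(=O)(=O)c2ccc(C)cc2)cc1OS(=O)(=O)c1ccc(C)cc1 | intermediate
9 | 2-[3,4-bis(benzyloxy)phenyl]-3,4-dioxo-3,4-dihydro-2H-chromene-5,7-diyl bis(4-methylbenzenesulfonate), racemic, not isolated | O=C1C(=O)c2c(OS(=O)(=O)c3ccc(C)cc3)cc(OS(=O)(=O)c3ccc(C)cc3)cc2OC1c1ccc(OCc2ccccc2)c(OCc2ccccc2)c1 | intermediate
10 | 2-[3,4-bis(benzyloxy)phenyl]-3-hydroxy-4-oxo-4H-chromene-5,7-diyl bis(4-methylbenzenesulfonate) | O=c1c(O)c(-c2ccc(OCc3ccccc3)c(OCc3ccccc3)c2)oc2cc(OS(=O)(=O)c3ccc(C)cc3)cc(OS(=O)(=O)c3ccc(C)cc3)c12 | intermediate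
11 | 2-[3,4-bis(benzyloxy)phenyl]-3,5,7-trihydroxy-4H-chromen-4-one | O=c1c(O)c(-c2ccc(OCc3ccccc3)c(OCc3ccccc3)c2)oc2cc(O)cc(O)c12 | intermediate
12 | bis(triethylammonium) 2-[3,4-bis(benzyloxy)phenyl]-5-hydroxy-4-oxo-4H-chromene-3,7-diyl disulfate | CC[NH+](CC)CC.CC[NH+](CC)CC.O=c1c(OS(=O)(=O)[O-])c(-c2ccc(OCc3ccccc3)c(OCc3ccccc3)c2)oc2cc(OS(=O)(=O)[O-])cc(O)c12 | intermediate
13 | bis(triethylammonium) 2-(3,4-dihydroxyphenyl)-5-hydroxy-4-oxo-4H-chromene-3,7-diyl disulfate, not isolated | CC[NH+](CC)CC.CC[NH+](CC)CC.O=c1c(OS(=O)(=O)[O-])c(-c2ccc(O)c(O)c2)oc2cc(OS(=O)(=O)[O-])cc(O)c12 | intermediate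
14 | quercetin 3,7-di-O-sulfate, 2-(3,4-dihydroxyphenyl)-5-hydroxy-4-oxo-4H-chromene-3,7-diyl bis(hydrogen sulfate) | O=c1c(OS(=O)(=O)O)c(-c2ccc(O)c(O)c2)oc2cc(OS(=O)(=O)O)cc(O)c12 | target

## Step count and least certain steps

Total step count: 7. Longest linear sequence: 7 steps (1 to 14); 2 and 4 are commercial and enter in steps 1 and 2.

Step 4 (key step). The benzylic bromide, activated by the para benzyloxy group, may be solvolysed before O1 is released, which would leave a benzylic hydroxyl that cannot be displaced. Competing processes are E2 loss of HBr to a bromo-aurone, reductive loss of bromine back to the alkene, benzilic acid rearrangement of the open diketone and early sulfonate cleavage. Fallback: starting from 6, the alkali is replaced by silver-assisted hydrolysis (AgNO3, aqueous acetone, 0–20 °C). This should exchange both bromides for hydroxyl without any base and give the hemiketal diol 2-{[3,4-bis(benzyloxy)phenyl](hydroxy)methyl}-2-hydroxy-3-oxo-2,3-dihydro-1-benzofuran-4,6-diyl bis(4-methylbenzenesulfonate) F1. A catalytic amount of TsOH·H2O in warm 1,4-dioxane would then ionise the benzylic hydroxyl, and O1 would shift from the hemiketal carbon to the benzylic carbon while the hemiketal hydroxyl becomes the C3 carbonyl. This semipinacol-type ring enlargement leads to 9, and enolisation brings the route back at 10.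

Step 3. Electrophilic substitution on ring B, para to the 3′-benzyloxy group, may compete with addition, and the benzylic bromide may ionise during isolation (loss of HBr or hydrolysis), because that position is a 4-alkoxybenzylic one. Fallback: from 5, epoxidation with dimethyldioxirane in acetone at 0 °C, which is neutral and free of halogen and acid, should give the spiro-epoxide 3′-[3,4-bis(benzyloxy)phenyl]-3-oxo-3H-spiro[1-benzofuran-2,2′-oxirane]-4,6-diyl bis(4-methylbenzenesulfonate) F2 (racemic, oxygen added to one face of the Z alkene). F2 is the anhydro form of F1. TsOH·H2O in moist 1,4-dioxane would open it at the benzylic carbon and trigger the same acid-mediated ring enlargement, so this path replaces steps 3 and 4 together and comes back to the route at 10.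

Step 6. Sulfation may stop at O7 before O3 has reacted, or go on to O5 under forcing conditions, and the resulting anionic regioisomers are hard to separate. Fallback: from 11, the sulfates are introduced as neutral, protected diesters with 2,2,2-trichloroethyl chlorosulfate, Et3N and DMAP in THF. This gives 2-[3,4-bis(benzyloxy)phenyl]-5-hydroxy-4-oxo-4H-chromene-3,7-diyl bis(2,2,2-trichloroethyl) bis(sulfate) F3, which can be purified on silica and freed from regioisomers. Pd/C with HCO2NH4 in MeOH would then remove the trichloroethyl groups (reductive β-elimination) and the benzyl ethers in one operation, giving diammonium 2-(3,4-dihydroxyphenyl)-5-hydroxy-4-oxo-4H-chromene-3,7-diyl disulfate F4. Cold cation exchange as in step 7 returns the route at 14.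

Step 5. Warm alkali may open the pyranone ring of the flavonol by oxidation or hydrolysis, and the peri sulfonate at C5 may cleave incompletely because the enolate form weakens activation by the carbonyl. Fallback: from 3, the ring-A phenols are acylated with pivaloyl chloride (Et3N, DMAP, CH2Cl2) to (Z)-2-[3,4-bis(benzyloxy)benzylidene]-3-oxo-2,3-dihydro-1-benzofuran-4,6-diyl bis(2,2-dimethylpropanoate) F5. Bromine in CH2Cl2 at 0 °C gives 2-bromo-2-{bromo[3,4-bis(benzyloxy)phenyl]methyl}-3-oxo-2,3-dihydro-1-benzofuran-4,6-diyl bis(2,2-dimethylpropanoate) F6. Cold aqueous KOH in 1,4-dioxane performs the ring enlargement to 2-[3,4-bis(benzyloxy)phenyl]-3-hydroxy-4-oxo-4H-chromene-5,7-diyl bis(2,2-dimethylpropanoate) F7, whose activated aryl esters are saponified in the same flask at 20–40 °C. No hot alkali is needed, and the route is rejoined at 11.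

## Further compounds

F1 | step 4 | 2-{[3,4-bis(benzyloxy)phenyl](hydroxy)methyl}-2-hydroxy-3-oxo-2,3-dihydro-1-benzofuran-4,6-diyl bis(4-methylbenzenesulfonate), diastereomer mixture | O=C1c2c(OS(=O)(=O)c3ccc(C)cc3)cc(OS(=O)(=O)c3ccc(C)cc3)cc2OC1(O)C(O)c1ccc(OCc2ccccc2)c(OCc2ccccc2)c1
F2 | step 3 | 3′-[3,4-bis(benzyloxy)phenyl]-3-oxo-3H-spiro[1-benzofuran-2,2′-oxirane]-4,6-diyl bis(4-methylbenzenesulfonate), racemic, (2R,3′R) enantiomer drawn | O=C1c2c(OS(=O)(=O)c3ccc(C)cc3)cc(OS(=O)(=O)c3ccc(C)cc3)cc2O[C@@]12O[C@@H]2c1ccc(OCc2ccccc2)c(OCc2ccccc2)c1
F3 | step 6 | 2-[3,4-bis(benzyloxy)phenyl]-5-hydroxy-4-oxo-4H-chromene-3,7-diyl bis(2,2,2-trichloroethyl) bis(sulfate) | O=c1c(OS(=O)(=O)OCC(Cl)(Cl)Cl)c(-c2ccc(OCc3ccccc3)c(OCc3ccccc3)c2)oc2cc(OS(=O)(=O)OCC(Cl)(Cl)Cl)cc(O)c12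
F4 | step 6 | diammonium 2-(3,4-dihydroxyphenyl)-5-hydroxy-4-oxo-4H-chromene-3,7-diyl disulfate | [NH4+].[NH4+].O=c1c(OS(=O)(=O)[O-])c(-c2ccc(O)c(O)c2)oc2cc(OS(=O)(=O)[O-])cc(O)c12
F5 | step 5 | (Z)-2-[3,4-bis(benzyloxy)benzylidene]-3-oxo-2,3-dihydro-1-benzofuran-4,6-diyl bis(2,2-dimethylpropanoate) | O=C1/C(=C/c2ccc(OCc3ccccc3)c(OCc3ccccc3)c2)Oc2cc(OC(=O)C(C)(C)C)cc(OC(=O)C(C)(C)C)c21
F6 | step 5 | 2-bromo-2-{bromo[3,4-bis(benzyloxy)phenyl]methyl}-3-oxo-2,3-dihydro-1-benzofuran-4,6-diyl bis(2,2-dimethylpropanoate), racemic anti adduct, (2R,αS) enantiomer drawn | O=C1c2c(OC(=O)C(C)(C)C)cc(OC(=O)C(C)(C)C)cc2O[C@]1(Br)[C@@H](Br)c1ccc(OCc2ccccc2)c(OCc2ccccc2)c1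
F7 | step 5 | 2-[3,4-bis(benzyloxy)phenyl]-3-hydroxy-4-oxo-4H-chromene-5,7-diyl bis(2,2-dimethylpropanoate) | O=c1c(O)c(-c2ccc(OCc3ccccc3)c(OCc3ccccc3)c2)oc2cc(OC(=O)C(C)(C)C)cc(OC(=O)C(C)(C)C)c12
A1 | alternative 1 | 2-[3,4-bis(benzyloxy)phenyl]-5,7-bis(methoxymethoxy)-3-[2-(trimethylsilyl)ethoxy]chromen-4-one | C[Si](C)(C)CCOc1c(-c2ccc(OCc3ccccc3)c(OCc3ccccc3)c2)oc2cc(OCOC)cc(OCOC)c2c1=O
A2 | alternative 1 | tert-butyldimethylsilyl 2-{[3,4-bis(benzyloxy)benzoyl]oxy}-4,6-bis(methoxymethoxy)benzoate | CC(C)(C)[Si](C)(C)OC(=O)c1c(OCOC)cc(OCOC)cc1OC(=O)c1ccc(OCc2ccccc2)c(OCc2ccccc2)c1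
A3 | alternative 1 | {[2-(trimethylsilyl)ethoxy]methylidene}triphenylphosphorane | C[Si](C)(C)CCOC=P(c1ccccc1)(c1ccccc1)c1ccccc1
A4 | alternative 2 | 2-[3,4-bis(benzyloxy)phenyl]-5,7-bis(methoxymethoxy)chromen-4-one | COCOc1cc(OCOC)c2c(c1)oc(-c1ccc(OCc3ccccc3)c(OCc3ccccc3)c1)cc2=O
A5 | alternative 2 | 2-iodo-3,5-bis(methoxymethoxy)phenol | COCOc1cc(O)c(I)c(OCOC)c1
A6 | alternative 2 | 4-ethynyl-1,2-bis(benzyloxy)benzene | C#Cc1ccc(OCc2ccccc2)c(OCc2ccccc2)c1
A7 | alternative 2 | carbon monoxide | [C-]#[O+]
A8 | alternative 3 | 2-[3,4-bis(benzyloxy)phenyl]-5,7-difluoro-3-[(4-methoxybenzyl)oxy]chromen-4-one | COc1ccc(COc2c(-c3ccc(OCc4ccccc4)c(OCc4ccccc4)c3)oc3cc(F)cc(F)c3c2=O)cc1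
A9 | alternative 3 | 1-[3,4-bis(benzyloxy)phenyl]-2-[(4-methoxybenzyl)oxy]ethan-1-one | COc1ccc(COCC(=O)c2ccc(OCc3ccccc3)c(OCc3ccccc3)c2)cc1
A10 | alternative 3 | 2,4,6-trifluorobenzoyl chloride | O=C(Cl)c1c(F)cc(F)cc1F
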